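**Plan**

- **Cuts:** the three phenols are first masked as benzyl ethers. Ring C is then opened at the aryl ketone bond C4-C4a and at the ether bond O1-C2. Ring A finally loses its two diarylmethane bonds, C6-CH2 and C8-CH2.
- **Feature:** with C4-C4a open, ring A bears oxygen at C5, C7 and C8a and benzyl groups at C6 and C8. C4a is therefore its only C-H, ortho to O1 and O5 and para to the C7 methoxy group, so an acyl electrophile tethered at O1 has a single, strongly activated site.
- **Forward, ring A:** all four benzene rings are bought. Both benzyl groups go onto a 2,6-dihydroxy-4-methoxybenzoate whose ester blocks the future C4a, one hydroxyl is benzylated, and the ester leaves as CO2.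
- **Forward, ring C:** the C2-C3-C4 chain with ring B is joined at O1 as a 1-phenylallyl ether and its vinyl end is raised to the acid. Ring C, the only ring made, is then closed and hydrogenolysis ends the route.
- **Stereochemistry:** the single centre C2 (S) comes from the chiral iridium-phosphoramidite catalyst in the O1-C2 bond formation and is only carried along afterwards.

Key step: step 7

Assumption: the (Sa,Sc,Sc) ligand is taken to be the enantiomer that gives the (S)-ether in step 4; the sense of induction should be checked on a simple phenol, and the equally available mirror-image ligand is used if the check demands it.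

**Step 1**
Reactants: 1 methyl 2,6-dihydroxy-4-methoxybenzoate; 2 2-(benzyloxy)benzyl alcohol (2.2 equiv)
Product: 4 methyl 3,5-bis[2-(benzyloxy)benzyl]-2,6-dihydroxy-4-methoxybenzoate, via monobenzylated benzoate 3 (not isolated)
Conditions: Sc(OTf)3 (10 mol %), MeNO2, 40 °C, slow addition of 2
Reagents that add atoms: none
Why: Friedel-Crafts benzylation with a benzylic alcohol under Lewis acid catalysis, in which Sc(OTf)3 ionises 2 to an ortho-alkoxy-stabilised benzylic cation that is captured at C3 and then C5 of 1, the two positions ortho/para to all three oxygen donors and only meta to the ester, while the ester keeps the third ring position closed, as in the alkylation of ester-blocked resorcinols.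

**Step 2**
Reactants: 4 methyl 3,5-bis[2-(benzyloxy)benzyl]-2,6-dihydroxy-4-methoxybenzoate
Product: 5 methyl 2-(benzyloxy)-3,5-bis[2-(benzyloxy)benzyl]-6-hydroxy-4-methoxybenzoate
Conditions: BnBr (1.05 equiv), K2CO3 (1.1 equiv), acetone, reflux
Reagents that add atoms: benzyl bromide, BrCc1ccccc1
Why: Williamson etherification, in which the two hydroxyl groups of 4 are equivalent and, once one is benzylated, the other is held in a strong hydrogen bond to the ester carbonyl and reacts far more slowly, so one equivalent of BnBr should stop at the monoether.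

**Step 3**
Reactants: 5 methyl 2-(benzyloxy)-3,5-bis[2-(benzyloxy)benzyl]-6-hydroxy-4-methoxybenzoate
Product: 7 5-(benzyloxy)-2,4-bis[2-(benzyloxy)benzyl]-3-methoxyphenol, via benzoic acid 6 (not isolated)
Conditions: KOH (10 equiv), DMSO/H2O (4:1), 100 °C, N2; then 3 M HCl to pH 2, 70 °C
Reagents that add atoms: none
Why: Ester saponification followed by protodecarboxylation, since acid 6 carries oxygen donors ortho, ortho and para to the carboxyl-bearing carbon, so ipso protonation and loss of CO2 should occur on gentle heating as with other 2,4,6-trioxygenated benzoic acids, and the benzyl and methyl ethers are inert to both media.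

**Step 4**
Reactants: 7 5-(benzyloxy)-2,4-bis[2-(benzyloxy)benzyl]-3-methoxyphenol; 8 (E)-cinnamyl methyl carbonate (1.5 equiv)
Product: 10 (S)-1-(benzyloxy)-2,4-bis[2-(benzyloxy)benzyl]-3-methoxy-5-[(1-phenylprop-2-en-1-yl)oxy]benzene, via lithium phenoxide 9 (not isolated)
Conditions: n-BuLi (1.0 equiv), THF, -78 to 0 °C; then 8, [Ir(cod)Cl]2 (2 mol %), (Sa,Sc,Sc)-O,O'-(1,1'-binaphthyl-2,2'-diyl)-N,N-bis(1-phenylethyl)phosphoramidite (4 mol %, catalyst preformed with n-PrNH2 at 50 °C), THF, rt; aqueous work-up
Reagents that add atoms: none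
Why: Iridium-catalysed asymmetric allylic etherification of an aryloxide with a linear cinnamyl carbonate, in which the cyclometalated iridium-phosphoramidite species ionises 8 to a cinnamyl complex bound through one face and the phenoxide attacks the phenyl-bearing terminus anti to the metal, so the branched ether forms with C2 fixed as (S) by the ligand configuration, ortho-alkyl and electron-rich aryloxides lying within the known scope.

**Step 5**
Reactants: 10 (S)-1-(benzyloxy)-2,4-bis[2-(benzyloxy)benzyl]-3-methoxy-5-[(1-phenylprop-2-en-1-yl)oxy]benzene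
Product: 12 (S)-3-{5-(benzyloxy)-2,4-bis[2-(benzyloxy)benzyl]-3-methoxyphenoxy}-3-phenylpropan-1-ol, via B-alkyl-9-BBN adduct 11 (not isolated)
Conditions: 9-BBN (1.5 equiv), THF, 0 °C to rt; then aq NaOH, 30 % H2O2, 0 °C
Reagents that add atoms: hydrogen peroxide, OO
Why: Brown hydroboration-oxidation, in which the bulky 9-BBN places boron on the terminal carbon of the monosubstituted alkene, remote from the allylic C-O bond so that no beta-elimination can follow, and alkaline peroxide replaces boron by hydroxyl without touching C2.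

**Step 6**
Reactants: 12 (S)-3-{5-(benzyloxy)-2,4-bis[2-(benzyloxy)benzyl]-3-methoxyphenoxy}-3-phenylpropan-1-ol
Product: 14 (S)-3-{5-(benzyloxy)-2,4-bis[2-(benzyloxy)benzyl]-3-methoxyphenoxy}-3-phenylpropanoic acid, via aldehyde 13 (not isolated)
Conditions: TEMPO (2,2,6,6-tetramethylpiperidin-1-oxyl, 20 mol %), PhI(OAc)2 (2.5 equiv), CH2Cl2/H2O (2:1), 0 °C to rt
Reagents that add atoms: water, O
Why: TEMPO/PhI(OAc)2 oxidation of a primary alcohol to the acid through aldehyde 13 and its hydrate, run in a weakly acidic, hypochlorite-free medium that avoids both retro-oxa-Michael loss of the aryloxide from 13 and chlorination of ring A.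

**Step 7**
Reactants: 14 (S)-3-{5-(benzyloxy)-2,4-bis[2-(benzyloxy)benzyl]-3-methoxyphenoxy}-3-phenylpropanoic acid
Product: 16 (2S)-5-(benzyloxy)-6,8-bis[2-(benzyloxy)benzyl]-7-methoxy-2-phenylchroman-4-one, via acyl trifluoroacetate 15 (not isolated)
Conditions: (CF3CO)2O (2 equiv), CH2Cl2, 0 °C to rt
Reagents that add atoms: none
Why: This is the intramolecular Friedel-Crafts acylation of a 3-aryloxypropanoic acid, the standard entry to chroman-4-ones: (CF3CO)2O converts the acid into acyl trifluoroacetate 15, C4a attacks its non-fluorinated carbonyl (as such or as the acylium ion pair), and loss of the C4a proton from the arenium ion gives the aryl ketone and CF3CO2H. Ring C closes in a 6-exo-trig mode at the acyl carbon, with the C4a=C8a bond of ring A endocyclic. No stereocentre is created, and the C2 configuration from step 4 only has to persist, which it should because neither the C2-O1 nor the C2-H bond takes part. Site selectivity is secured by the substrate, since C4a is the one unsubstituted carbon of ring A and is activated by O1 and the C5 benzyloxy group (ortho) and by the C7 methoxy group (para), whereas the pendant monoalkoxy rings are far less nucleophilic and could be reached only through nine-membered or larger rings. Chemoselectivity requires an activator that spares the secondary benzylic C2-O1 bond and the benzyl ethers: ring A is nucleophilic enough for the mixed anhydride to react near 0 °C without a Lewis acid, the only acid present is a few equivalents of dilute CF3CO2H, and the absence of base closes the E1cB path to a cinnamoyl derivative.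

**Step 8**
Reactants: 16 (2S)-5-(benzyloxy)-6,8-bis[2-(benzyloxy)benzyl]-7-methoxy-2-phenylchroman-4-one
Product: 17 7-methoxydichamanetin, (2S)-5-hydroxy-6,8-bis(2-hydroxybenzyl)-7-methoxy-2-phenylchroman-4-one
Conditions: H2 (1 atm), 10 % Pd/C, EtOAc/MeOH, rt, stopped after uptake of 3 equiv H2
Reagents that add atoms: none
Why: Catalytic hydrogenolysis of benzyl aryl ethers, in which the three unhindered primary O-benzyl groups should be cleaved faster than the endocyclic secondary C2-O1 bond or the conjugated C4 ketone is attacked, as in routine debenzylation of flavanones, and the neutral medium gives no opening to the chalcone, so C2 stays (S).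

**Compound list**

1 | methyl 2,6-dihydroxy-4-methoxybenzoate | COC(=O)c1c(O)cc(OC)cc1O | starting material
2 | 2-(benzyloxy)benzyl alcohol | OCc1ccccc1OCc1ccccc1 | starting material
3 | methyl 3-[2-(benzyloxy)benzyl]-2,6-dihydroxy-4-methoxybenzoate | COC(=O)c1c(O)cc(OC)c(Cc2ccccc2OCc2ccccc2)c1O | intermediate
4 | methyl 3,5-bis[2-(benzyloxy)benzyl]-2,6-dihydroxy-4-methoxybenzoate | COC(=O)c1c(O)c(Cc2ccccc2OCc2ccccc2)c(OC)c(Cc2ccccc2OCc2ccccc2)c1O | intermediate
5 | methyl 2-(benzyloxy)-3,5-bis[2-(benzyloxy)benzyl]-6-hydroxy-4-methoxybenzoate | COC(=O)c1c(O)c(Cc2ccccc2OCc2ccccc2)c(OC)c(Cc2ccccc2OCc2ccccc2)c1OCc1ccccc1 | intermediate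
6 | 2-(benzyloxy)-3,5-bis[2-(benzyloxy)benzyl]-6-hydroxy-4-methoxybenzoic acid | OC(=O)c1c(O)c(Cc2ccccc2OCc2ccccc2)c(OC)c(Cc2ccccc2OCc2ccccc2)c1OCc1ccccc1 | intermediate
7 | 5-(benzyloxy)-2,4-bis[2-(benzyloxy)benzyl]-3-methoxyphenol | Oc1cc(OCc2ccccc2)c(Cc2ccccc2OCc2ccccc2)c(OC)c1Cc1ccccc1OCc1ccccc1 | intermediate
8 | (E)-cinnamyl methyl carbonate | COC(=O)OC/C=C/c1ccccc1 | starting material
9 | lithium 5-(benzyloxy)-2,4-bis[2-(benzyloxy)benzyl]-3-methoxyphenoxide | [Li+].[O-]c1cc(OCc2ccccc2)c(Cc2ccccc2OCc2ccccc2)c(OC)c1Cc1ccccc1OCc1ccccc1 | intermediate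
10 | (S)-1-(benzyloxy)-2,4-bis[2-(benzyloxy)benzyl]-3-methoxy-5-[(1-phenylprop-2-en-1-yl)oxy]benzene | C=C[C@@H](c1ccccc1)Oc1cc(OCc2ccccc2)c(Cc2ccccc2OCc2ccccc2)c(OC)c1Cc1ccccc1OCc1ccccc1 | intermediate
11 | (S)-9-(3-{5-(benzyloxy)-2,4-bis[2-(benzyloxy)benzyl]-3-methoxyphenoxy}-3-phenylpropyl)-9-borabicyclo[3.3.1]nonane | C1CCC2CCCC1B2CC[C@@H](c1ccccc1)Oc1cc(OCc2ccccc2)c(Cc2ccccc2OCc2ccccc2)c(OC)c1Cc1ccccc1OCc1ccccc1 | intermediate
12 | (S)-3-{5-(benzyloxy)-2,4-bis[2-(benzyloxy)benzyl]-3-methoxyphenoxy}-3-phenylpropan-1-ol | OCC[C@@H](c1ccccc1)Oc1cc(OCc2ccccc2)c(Cc2ccccc2OCc2ccccc2)c(OC)c1Cc1ccccc1OCc1ccccc1 | intermediate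
13 | (S)-3-{5-(benzyloxy)-2,4-bis[2-(benzyloxy)benzyl]-3-methoxyphenoxy}-3-phenylpropanal | O=CC[C@@H](c1ccccc1)Oc1cc(OCc2ccccc2)c(Cc2ccccc2OCc2ccccc2)c(OC)c1Cc1ccccc1OCc1ccccc1 | intermediate
14 | (S)-3-{5-(benzyloxy)-2,4-bis[2-(benzyloxy)benzyl]-3-methoxyphenoxy}-3-phenylpropanoic acid | OC(=O)C[C@@H](c1ccccc1)Oc1cc(OCc2ccccc2)c(Cc2ccccc2OCc2ccccc2)c(OC)c1Cc1ccccc1OCc1ccccc1 | intermediate
15 | (S)-3-{5-(benzyloxy)-2,4-bis[2-(benzyloxy)benzyl]-3-methoxyphenoxy}-3-phenylpropanoic trifluoroacetic anhydride | O=C(OC(=O)C(F)(F)F)C[C@@H](c1ccccc1)Oc1cc(OCc2ccccc2)c(Cc2ccccc2OCc2ccccc2)c(OC)c1Cc1ccccc1OCc1ccccc1 | intermediate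
16 | (2S)-5-(benzyloxy)-6,8-bis[2-(benzyloxy)benzyl]-7-methoxy-2-phenylchroman-4-one | COc1c(Cc2ccccc2OCc2ccccc2)c(OCc2ccccc2)c2c(c1Cc1ccccc1OCc1ccccc1)O[C@H](c1ccccc1)CC2=O | intermediate
17 | 7-methoxydichamanetin, (2S)-5-hydroxy-6,8-bis(2-hydroxybenzyl)-7-methoxy-2-phenylchroman-4-one | COc1c(Cc2ccccc2O)c(O)c2c(c1Cc1ccccc1O)O[C@H](c1ccccc1)CC2=O | target

Total step count: 8. Longest linear sequence: 8 steps (1 to 17); 2 and 8 are bought and enter directly.

**Steps most likely to fail**

(a) Step 1. The benzylic cation may condense with the alkoxyarene ring of a second molecule of 2 (oligomerisation). The reaction may also stall after the first benzylation, or the acid may strip or transfer a benzyl ether.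
The fallback sets out from 1 and changes both the electrophile and the timing of protection. Compound 1 is heated with unprotected 2-hydroxybenzyl alcohol and ZnCl2 in dioxane, so that a zinc-bound ortho-quinone methide type species is trapped at C3 and C5. This gives methyl 2,6-dihydroxy-3,5-bis(2-hydroxybenzyl)-4-methoxybenzoate F1. Treatment with BnBr (3 equiv) and K2CO3 in acetone etherifies the two pendant phenols and one ring A hydroxyl and leaves the ester-chelated hydroxyl free. The route is rejoined at 5.

(b) Step 4. The ortho-substituted, very electron-rich phenoxide may attack slowly or unselectively. The consequences would be erosion of branched selectivity, allylation at the free ring carbon instead of oxygen, or re-ionisation of the product ether with loss of enantiomeric purity.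
The fallback sets out from 7 and takes the stereocentre from the chiral pool of reagents by SN2 inversion. Commercial (R)-1-phenylpropane-1,3-diol is silylated at its primary hydroxyl (TBSCl, imidazole, CH2Cl2) to (R)-3-[(tert-butyldimethylsilyl)oxy]-1-phenylpropan-1-ol F2. Mitsunobu coupling of F2 with 7 (PPh3, DIAD, toluene, 0 °C) proceeds with inversion to (S)-tert-butyl(3-{5-(benzyloxy)-2,4-bis[2-(benzyloxy)benzyl]-3-methoxyphenoxy}-3-phenylpropoxy)dimethylsilane F3. Bu4NF in THF removes the silyl group, and the route is rejoined at 12, so steps 4 and 5 are bypassed.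

(c) Step 7. The acid released may ionise the benzylic C2-O1 bond, which would cause racemisation or loss of the phenol. The anhydride may trifluoroacetylate C4a directly, or closure may be sluggish because C4a is crowded by two ortho oxygen substituents.
The fallback sets out from 14 and forms the same C4-C4a bond with reversed polarity, as a Parham cyclisation.

- Acid 14 is converted with carbonyldiimidazole and MeNHOMe·HCl into the Weinreb amide (S)-3-{5-(benzyloxy)-2,4-bis[2-(benzyloxy)benzyl]-3-methoxyphenoxy}-N-methoxy-N-methyl-3-phenylpropanamide F4.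
- NBS in CH2Cl2 at 0 °C brominates the single free ring A carbon to give (S)-3-{3-(benzyloxy)-2-bromo-4,6-bis[2-(benzyloxy)benzyl]-5-methoxyphenoxy}-N-methoxy-N-methyl-3-phenylpropanamide F5.
- Bromine-lithium exchange (n-BuLi, THF, -78 °C) generates the aryllithium, which adds to the amide carbonyl. The route is rejoined at 16.

**Further compounds**

F1 | step 1 | methyl 2,6-dihydroxy-3,5-bis(2-hydroxybenzyl)-4-methoxybenzoate | COC(=O)c1c(O)c(Cc2ccccc2O)c(OC)c(Cc2ccccc2O)c1O
F2 | step 4 | (R)-3-[(tert-butyldimethylsilyl)oxy]-1-phenylpropan-1-ol | CC(C)(C)[Si](C)(C)OCC[C@H](c1ccccc1)O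
F3 | step 4 | (S)-tert-butyl(3-{5-(benzyloxy)-2,4-bis[2-(benzyloxy)benzyl]-3-methoxyphenoxy}-3-phenylpropoxy)dimethylsilane | CC(C)(C)[Si](C)(C)OCC[C@@H](c1ccccc1)Oc1cc(OCc2ccccc2)c(Cc2ccccc2OCc2ccccc2)c(OC)c1Cc1ccccc1OCc1ccccc1
F4 | step 7 | (S)-3-{5-(benzyloxy)-2,4-bis[2-(benzyloxy)benzyl]-3-methoxyphenoxy}-N-methoxy-N-methyl-3-phenylpropanamide | CON(C)C(=O)C[C@@H](c1ccccc1)Oc1cc(OCc2ccccc2)c(Cc2ccccc2OCc2ccccc2)c(OC)c1Cc1ccccc1OCc1ccccc1
F5 | step 7 | (S)-3-{3-(benzyloxy)-2-bromo-4,6-bis[2-(benzyloxy)benzyl]-5-methoxyphenoxy}-N-methoxy-N-methyl-3-phenylpropanamide | CON(C)C(=O)C[C@@H](c1ccccc1)Oc1c(Br)c(OCc2ccccc2)c(Cc2ccccc2OCc2ccccc2)c(OC)c1Cc1ccccc1OCc1ccccc1
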